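**Retrosynthetic overview**
1. Locants follow the carbon chain: C1–C3 sec-butyl (C3 is the methine); ring A = C4, C5, C6, C11, C12, C13; ring B = C6–C11; side chain C14(=O)–C15=C16–OMe. β is the ring face of the C5 methyl, α that of the C4 sec-butyl.
2. Enabling feature: the ring-fusion α-ketol C11(OH)–C12(=O) of ring A, with the 1,3-placed oxygen at C9 of ring B. C11/C12 is a latent cyclohexane-1,2-dione: its enol is nucleophilic at C6 and its C11 carbonyl accepts an aldol. Ring B (C7–C10 = pent-3-en-2-one) is therefore annulated through C6–C7 (Michael) and C10–C11 (aldol) in one operation.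
3. After the key step: C9–CH3 by methyl addition to the C9 ketone; C14–C15 by ethynyl addition to the C14 aldehyde, oxidation, then C16–OMe by addition of methanol to the ynone.
4. Before the key step: ring A by an enantioselective Diels–Alder reaction (C4–C5 and C6–C11) of methacrolein with the 2-silyloxy diene made from (S)-2-methylbutan-1-ol; C13–OH by Rubottom oxidation; C11 oxidation by SeO2.
5. Order of ring formation: ring A (step 5), then ring B (step 9).

Key step: step 9

Remark: the sense of induction of the two chiral catalysts (steps 5 and 9) is assigned by analogy with their accepted transition-state models; the C3 centre comes from the chiral pool and is never touched.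

Step 1
Reactants: 1 (S)-2-methylbutan-1-ol; 2 ethyl 2-(triphenylphosphoranylidene)propanoate
Product: 4 ethyl (S,E)-2,4-dimethylhex-2-enoate, via (S)-2-methylbutanal 3 (not isolated)
Conditions: PhI(OAc)2, 2,2,6,6-tetramethylpiperidin-1-oxyl (10 mol %), CH2Cl2, 0 → 25 °C; then 2, 25 → 40 °C
Reagents that add atoms: none
Why: The nitroxyl-catalysed oxidation should give the configurationally labile aldehyde, which is trapped at once in an E-selective Wittig olefination with the stabilized α-methyl ylide, so that C3 is carried over from the chiral pool.

Step 2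
Reactants: 4 ethyl (S,E)-2,4-dimethylhex-2-enoate
Product: 5 (S,E)-N-methoxy-N,2,4-trimethylhex-2-enamide
Conditions: MeNH(OMe)·HCl, i-PrMgCl, THF, −20 °C
Reagents that add atoms: N,O-dimethylhydroxylamine hydrochloride CNOC.Cl
Why: Direct aminolysis of the ester by the chloromagnesium amide (Weinreb amide formation) should proceed without touching the alkene geometry or the C3 centre.

Step 3
Reactants: 5 (S,E)-N-methoxy-N,2,4-trimethylhex-2-enamide
Product: 6 (S,E)-3,5-dimethylhept-3-en-2-one
Conditions: MeMgBr, THF, 0 °C
Reagents that add atoms: methylmagnesium bromide C[Mg]Br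
Why: Weinreb ketone synthesis, in which the chelated tetrahedral intermediate prevents over-addition and conjugate addition.

Step 4
Reactants: 6 (S,E)-3,5-dimethylhept-3-en-2-one
Product: 7 (S,E)-tert-butyl[(3,5-dimethylhepta-1,3-dien-2-yl)oxy]dimethylsilane
Conditions: TBSOTf, Et3N, CH2Cl2, 0 °C
Reagents that add atoms: tert-butyldimethylsilyl trifluoromethanesulfonate CC(C)(C)[Si](C)(C)OS(=O)(=O)C(F)(F)F
Why: Soft enolization of the methyl ketone at the methyl group should give the cross-conjugated 2-silyloxy diene without touching the (E)-alkene or the allylic C3 centre.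

Step 5
Reactants: 7 (S,E)-tert-butyl[(3,5-dimethylhepta-1,3-dien-2-yl)oxy]dimethylsilane; 8 methacrolein
Product: 9 2-[(S)-butan-2-yl]-4-[(tert-butyldimethylsilyl)oxy]-1,3-dimethylcyclohex-3-ene-1-carbaldehyde with formyl cis to sec-butyl (C4 sec-butyl α, C5 formyl α, C5 methyl β)
Conditions: (R)-3,3-diphenyl-1-(o-tolyl)tetrahydro-1H,3H-pyrrolo[1,2-c][1,3,2]oxazaborole (C24H24BNO, 15 mol %), HN(SO2CF3)2 (12 mol %), CH2Cl2, −78 → −40 °C
Reagents that add atoms: none
Why: Catalytic enantioselective Diels–Alder reaction that forms ring A (C4–C5 and C6–C11): the 2-silyloxy group (para) and the terminal alkyl group (ortho) both place the quaternary C5 next to C4, the acid-bound formyl group reacts endo so that formyl and sec-butyl become cis, and the (R)-oxazaborolidinium ion, which holds the s-trans enal through boron and a formyl C–H···O contact and covers the Re face of C5, should set C4 and C5 by catalyst control over the weak bias of C3.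

Step 6
Reactants: 9 Diels–Alder adduct
Product: 11 2-[(S)-butan-2-yl]-3-hydroxy-1,3-dimethyl-4-oxocyclohexane-1-carbaldehyde (C13 hydroxyl β, C13 methyl α), via silyloxy epoxide 10 (not isolated)
Conditions: dimethyldioxirane, acetone/CH2Cl2, −78 → −20 °C; then 1 M aq. HCl, THF, 0 °C
Reagents that add atoms: dimethyldioxirane CC1(C)OO1
Why: Rubottom oxidation, in which the tetrasubstituted silyl enol ether is epoxidized on the β face, away from the C4 sec-butyl and C5 formyl groups on the α face, and the silyloxy epoxide is hydrolysed to the α-hydroxy ketone, which sets C13.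

Step 7
Reactants: 11 hydroxy keto aldehyde
Product: 12 3-[(S)-butan-2-yl]-4-(1,3-dioxolan-2-yl)-2-hydroxy-2,4-dimethylcyclohexan-1-one
Conditions: ethylene glycol, pyridinium p-toluenesulfonate (10 mol %), benzene, reflux, Dean–Stark
Reagents that add atoms: ethylene glycol OCCO
Why: Chemoselective acetalization of the aldehyde, since the ketone next to the tertiary carbinol is deactivated and hindered; the acetal masks C14 through the base and organometallic steps.

Step 8
Reactants: 12 dioxolane ketone
Product: 13 5-[(S)-butan-2-yl]-4-(1,3-dioxolan-2-yl)-2,6-dihydroxy-4,6-dimethylcyclohex-2-en-1-one (diosphenol form of the ring A 1,2-dione, enol C6=C11)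
Conditions: SeO2, 1,4-dioxane/H2O (30:1), 90 °C
Reagents that add atoms: selenium dioxide O=[Se]=O
Why: Riley oxidation of the only enolizable α-methylene (C11, because C13 is quaternary) should give the 1,2-dione, which rests as the diosphenol with its enol towards C6 and leaves all stereocentres untouched.

Step 9
Reactants: 13 diosphenol; 14 (E)-pent-3-en-2-one
Product: 16 trans-fused ring B ketol (C9 ketone, C11 hydroxyl β, H6 α, C7 methyl α and equatorial, C12 ketone, C13 hydroxyl β), via Michael adduct 15 (not isolated)
Conditions: 9-amino-9-deoxy-epi-quinine (C20H25N3O, 20 mol %), CF3CO2H (40 mol %), THF, 25 °C; then pyrrolidine (30 mol %), AcOH (30 mol %), 40 °C, same flask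
Reagents that add atoms: none
Why: The primary amine salt converts 14 into an (E)-iminium ion that is attacked at C7 by C6 of diosphenol 13, the only enolizable carbon of the dione because C13 is quaternary, to give 15; 15 equilibrates with its C11-keto tautomer, and the terminal enamine of the C9 ketone then adds through C10 to the C11 carbonyl, which is activated by the adjacent C12 carbonyl. The closest known reaction type is the amine-catalysed Michael/aldol (Robinson-type) annulation of cyclic dicarbonyl compounds with enones stopped at the ketol stage, including the domino Michael/aldol reactions of cyclohexane-1,2-diones with unsaturated carbonyl compounds. Ring B is closed by a 6-(enolendo)-exo-trig aldol addition. C7 is set by the catalyst, which shields one face of the iminium ion and, by analogy with its additions of cyclic enols to (E)-enones, should give the 7R centre regardless of ring A, since C6 is planar again in 15. C6 and C11 are set by the substrate: with ring A in the chair that has the C4 sec-butyl group axial on the α face, the β-methyl at C5 and the β-hydroxyl at C13 are syn-axial to C11, so C10 enters equatorially from the α side through a chair-like ring B with the C7 methyl equatorial, which places H6 α and the C11 hydroxyl β (axial) and gives the trans ring fusion, and the reversible aldol lets other ketols return through 15. The step needs C- over O-alkylation at C6 and closure from C10 to C11 instead of from C8 to C12; the soft iminium acceptor secures the first, and the position of C12 next to the quaternary C13, where only a strained bridged five-membered ring could form, secures the second.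

Step 10
Reactants: 16 ring B ketol
Product: 17 C9 tertiary carbinol (C9 hydroxyl β and axial, C9 methyl α and equatorial), dioxolane retained
Conditions: MeMgBr (excess), THF, −78 → −40 °C
Reagents that add atoms: methylmagnesium bromide C[Mg]Br
Why: Grignard 1,2-addition to the only unhindered ketone (C12 lies between two fully substituted carbons), with equatorial attack from the α side because the axial C11 oxygen blocks the β-axial trajectory, which should give the axial β-hydroxyl and equatorial methyl at C9.

Step 11
Reactants: 17 dioxolane triol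
Product: 18 C14 aldehyde (free C9, C11, C13 hydroxyls, C12 ketone)
Conditions: 1 M aq. HCl/THF (1:2), 25 °C
Reagents that add atoms: water O
Why: Acid-catalysed acetal hydrolysis under conditions that the tertiary alcohols should survive, and no lactol can form because C14 is α while all hydroxyls are β.

Step 12
Reactants: 18 aldehyde
Product: 19 C14 propargylic alcohol (mixture of C14 epimers, both carried on)
Conditions: HC≡CMgBr (excess), THF, −20 → 0 °C
Reagents that add atoms: ethynylmagnesium bromide C#C[Mg]Br
Why: 1,2-addition of the alkynyl Grignard reagent to the aldehyde, which is far more reactive than the doubly α-quaternary C12 ketone; the new carbinol centre is removed in the next step.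

Step 13
Reactants: 19 propargylic alcohol
Product: 20 C14 ynone (terminal alkyne)
Conditions: MnO2 (activated, excess), CH2Cl2, 25 °C
Reagents that add atoms: none
Why: Selective oxidation of the propargylic secondary alcohol by MnO2, to which the three tertiary alcohols are inert.

Step 14
Reactants: 20 ynone
Product: 21 CNP0304150.3
Conditions: MeOH, 1,4-diazabicyclo[2.2.2]octane (10 mol %), 0 → 25 °C
Reagents that add atoms: methanol CO
Why: Amine-catalysed conjugate addition of methanol to the terminal ynone should give the thermodynamically favoured (E)-β-methoxy enone, completing the side chain without touching any stereocentre.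

**Compound list**
1 | (S)-2-methylbutan-1-ol | CC[C@H](C)CO | starting material
2 | ethyl 2-(triphenylphosphoranylidene)propanoate | CCOC(=O)C(C)=P(c1ccccc1)(c1ccccc1)c1ccccc1 | starting material
3 | (S)-2-methylbutanal | CC[C@H](C)C=O | intermediate (not isolated)
4 | ethyl (S,E)-2,4-dimethylhex-2-enoate | CC[C@H](C)/C=C(C)/C(=O)OCC | intermediate
5 | (S,E)-N-methoxy-N,2,4-trimethylhex-2-enamide | CC[C@H](C)/C=C(C)/C(=O)N(C)OC | intermediate
6 | (S,E)-3,5-dimethylhept-3-en-2-one | CC[C@H](C)/C=C(C)/C(C)=O | intermediate
7 | (S,E)-tert-butyl[(3,5-dimethylhepta-1,3-dien-2-yl)oxy]dimethylsilane | CC[C@H](C)/C=C(C)/C(=C)O[Si](C)(C)C(C)(C)C | intermediate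
8 | methacrolein | CC(=C)C=O | starting material
9 | ring A Diels–Alder adduct: 2-[(S)-butan-2-yl]-4-[(tert-butyldimethylsilyl)oxy]-1,3-dimethylcyclohex-3-ene-1-carbaldehyde, formyl cis to sec-butyl | CC[C@H](C)[C@@H]1[C@](C)(C=O)CCC(O[Si](C)(C)C(C)(C)C)=C1C | intermediate
10 | silyloxy epoxide of 9 (C12–C13 oxirane, oxygen on the β face) | CC[C@H](C)[C@@H]1[C@](C)(C=O)CC[C@@]2(O[Si](C)(C)C(C)(C)C)O[C@@]12C | intermediate (not isolated)
11 | 2-[(S)-butan-2-yl]-3-hydroxy-1,3-dimethyl-4-oxocyclohexane-1-carbaldehyde (C13 hydroxyl β, trans to sec-butyl) | CC[C@H](C)[C@@H]1[C@](C)(C=O)CCC(=O)[C@@]1(C)O | intermediate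
12 | 3-[(S)-butan-2-yl]-4-(1,3-dioxolan-2-yl)-2-hydroxy-2,4-dimethylcyclohexan-1-one | CC[C@H](C)[C@@H]1[C@](C)(C2OCCO2)CCC(=O)[C@@]1(C)O | intermediate
13 | diosphenol: 5-[(S)-butan-2-yl]-4-(1,3-dioxolan-2-yl)-2,6-dihydroxy-4,6-dimethylcyclohex-2-en-1-one | CC[C@H](C)[C@@H]1[C@](C)(C2OCCO2)C=C(O)C(=O)[C@@]1(C)O | intermediate
14 | (E)-pent-3-en-2-one | C/C=C/C(C)=O | starting material
15 | Michael adduct: diosphenol 13 carrying an (R)-4-oxopentan-2-yl group at C6 | CC[C@H](C)[C@@H]1[C@](C)(C2OCCO2)C([C@H](C)CC(C)=O)=C(O)C(=O)[C@@]1(C)O | intermediate (not isolated)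
16 | trans-decalin ketol: C9 ketone, C11 β-hydroxyl, α-H6, C7 α-methyl, C12 ketone, C13 β-hydroxyl/α-methyl, C4 α-sec-butyl, C5 β-methyl/α-dioxolanyl | CC[C@H](C)[C@@H]1[C@](C)(C3OCCO3)[C@H]2[C@H](C)CC(=O)C[C@]2(O)C(=O)[C@@]1(C)O | intermediate
17 | as 16 with C9 carrying β-hydroxyl and α-methyl | CC[C@H](C)[C@@H]1[C@](C)(C3OCCO3)[C@H]2[C@H](C)C[C@@](C)(O)C[C@]2(O)C(=O)[C@@]1(C)O | intermediate
18 | C14 aldehyde (dioxolane of 17 removed) | CC[C@H](C)[C@@H]1[C@](C)(C=O)[C@H]2[C@H](C)C[C@@](C)(O)C[C@]2(O)C(=O)[C@@]1(C)O | intermediate
19 | C14 propargylic alcohol (1-hydroxyprop-2-yn-1-yl at C5, both C14 epimers) | CC[C@H](C)[C@@H]1[C@](C)(C(O)C#C)[C@H]2[C@H](C)C[C@@](C)(O)C[C@]2(O)C(=O)[C@@]1(C)O | intermediate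
20 | C14 ynone (propynoyl at C5) | CC[C@H](C)[C@@H]1[C@](C)(C(=O)C#C)[C@H]2[C@H](C)C[C@@](C)(O)C[C@]2(O)C(=O)[C@@]1(C)O | intermediate
21 | CNP0304150.3 | CC[C@H](C)[C@@H]1[C@](C)(C(=O)/C=C/OC)[C@H]2[C@H](C)C[C@@](C)(O)C[C@]2(O)C(=O)[C@@]1(C)O | target

**Step count and risks**
Total step count: 14. Longest linear sequence: 14 steps (from 1).

Steps most likely to fail:

1. Step 9. The intermolecular C–C bond formation at C6, which sits next to the quaternary C5, may be slow, so that O-alkylation of the enol competes and the catalyst's control of the C7 face erodes. The adduct may also rest as the unreactive diosphenol 15, so that the aldol is slow or reverts. Fallback: from 13, Mitsunobu etherification of the enol hydroxyl with (R,E)-pent-3-en-2-ol (PPh3, diisopropyl azodicarboxylate, inversion) would give the (S)-pent-3-en-2-yl enol ether F1. Heating (xylene, 140 °C) would effect the diosphenol Claisen rearrangement, which forms C6–C7 intramolecularly through a chair-like transition state with the carbinol methyl equatorial and transfers the ether configuration to C7 (7R), giving the C6-pentenyl diosphenol F2. Wacker oxidation of its internal alkene (Pd(OAc)2, benzoquinone, HBF4, N,N-dimethylacetamide/MeCN/H2O), with oxygen entering at C9 remote from the branched C7, would give 15. This is then cyclized as a separate operation (pyrrolidine, AcOH, THF, 40 °C) and the route is rejoined at 16.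

2. Step 5. The formyl group may react exo, or the catalyst may fail to override the hindered, trisubstituted diene terminus, giving poor endo and facial selectivity at C4/C5; the silyl enol ether may also be lost to the strong acid. Fallback: from 7, a stoichiometric auxiliary replaces the catalyst. Pantolactone methacrylate F3 (enantiomer chosen for the C4/C5 configuration of 9; from methacryloyl chloride, pantolactone, Et3N) would undergo the Diels–Alder reaction with 7 under Et2AlCl (CH2Cl2, −78 °C) to give the pantolactone ester adduct F4. The facial sense is expected to follow the enantiomer used, as in the chelate model established for pantolactone acrylates. LiAlH4 would remove the auxiliary to give the neopentyl alcohol F5, and Dess–Martin periodinane/NaHCO3 would return the aldehyde, rejoining the route at 9.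

3. Step 10. Deprotonation of the C11 hydroxyl by the Grignard reagent may trigger retro-aldol opening of ring B, and delivery of methyl from the metal bound to the C11 oxygen may erode the facial selectivity at C9. Fallback: from 16, non-basic Lombardo methylenation (Zn, CH2Br2, TiCl4, THF) would give the C9 exocyclic methylene compound F6. Epoxidation directed by the C11 hydroxyl (VO(acac)2, t-BuOOH, CH2Cl2) would deliver oxygen on the β face to give the spiro-epoxide F7. MgI2 would open it at the methylene carbon to give the iodohydrin F8, and Bu3SnH/azobisisobutyronitrile would reduce the C–I bond, rejoining the route at 17.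

**Further compounds**
F1 | step 9 | (S)-pent-3-en-2-yl enol ether of diosphenol 13 | CC[C@H](C)[C@@H]1[C@](C)(C2OCCO2)C=C(O[C@@H](C)/C=C/C)C(=O)[C@@]1(C)O
F2 | step 9 | diosphenol carrying an (R,E)-pent-3-en-2-yl group at C6 | CC[C@H](C)[C@@H]1[C@](C)(C2OCCO2)C([C@H](C)/C=C/C)=C(O)C(=O)[C@@]1(C)O
F3 | step 5 | pantolactone methacrylate (one enantiomer; configuration of the auxiliary not encoded in the SMILES of F3 or F4) | C=C(C)C(=O)OC1C(=O)OCC1(C)C
F4 | step 5 | pantolactone ester analogue of adduct 9 | CC[C@H](C)[C@@H]1[C@](C)(C(=O)OC2C(=O)OCC2(C)C)CCC(O[Si](C)(C)C(C)(C)C)=C1C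
F5 | step 5 | neopentyl alcohol corresponding to 9 (hydroxymethyl at C5) | CC[C@H](C)[C@@H]1[C@](C)(CO)CCC(O[Si](C)(C)C(C)(C)C)=C1C
F6 | step 10 | C9 exocyclic methylene analogue of 16 | CC[C@H](C)[C@@H]1[C@](C)(C3OCCO3)[C@H]2[C@H](C)CC(=C)C[C@]2(O)C(=O)[C@@]1(C)O
F7 | step 10 | C9 spiro-epoxide (oxygen β) | CC[C@H](C)[C@@H]1[C@](C)(C3OCCO3)[C@H]2[C@H](C)C[C@]4(CO4)C[C@]2(O)C(=O)[C@@]1(C)O
F8 | step 10 | C9 iodohydrin (β-hydroxyl, α-iodomethyl) | CC[C@H](C)[C@@H]1[C@](C)(C3OCCO3)[C@H]2[C@H](C)C[C@@](CI)(O)C[C@]2(O)C(=O)[C@@]1(C)O
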